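Feature: each prenyl CH2 of the target sits on an aromatic carbon ortho to a phenolic oxygen (ring A: C5 next to O4; ring B: C3' next to O4'). This is the pattern left by an O-to-C [3,3] shift of an aryl 1,1-dimethylallyl ether.
Cuts: first the two aryl–CH2 bonds (ring A C5–CH2 and ring B C3'–CH2) in one operation, then the CH2–C(=O) bond of the β-diketone on the ring B side, then the two tertiary C–O ether bonds.
Forward: the ring A fragment comes from 2,4-dihydroxyacetophenone (O4 propargylation, O2 MOM cap, semi-hydrogenation). The ring B fragment comes from methyl 4-hydroxybenzoate (propargylation, semi-hydrogenation).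
The fragments are joined by a crossed Claisen condensation, both allyl groups are moved from oxygen to carbon by heating, and the MOM group comes off last. Both benzene rings are bought and no ring is built.
Stereochemistry: the target has no stereocentre and both alkenes end in gem-dimethyl groups, so only regiochemistry (ring A C5 against C3) needs control, and the O2 cap provides it.

Key step: step 7

Assumption: all β-diketones are drawn as diketo tautomers although they will be largely enolised, and the order of the two shifts in step 7 (ring A before ring B) is taken for bookkeeping only, since it does not change the product.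

Step 1
Reactants: 1 2,4-dihydroxyacetophenone; 2 3-chloro-3-methylbut-1-yne
Product: 3 1-[2-hydroxy-4-(2-methylbut-3-yn-2-yloxy)phenyl]ethanone
Conditions: K2CO3, KI (cat.), CuI (cat.), DMF, 60 °C, Ar
Reagents that add atoms: none
Why: Copper-assisted Williamson-type O-alkylation of a phenoxide with a tertiary propargylic chloride is the standard entry to aryl 1,1-dimethylpropargyl ethers, and it should stop at O4 because the 2-hydroxyl is hydrogen-bonded to the acetyl oxygen and is both less acidic and less nucleophilic.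

Step 2
Reactants: 3 1-[2-hydroxy-4-(2-methylbut-3-yn-2-yloxy)phenyl]ethanone
Product: 4 1-[2-(methoxymethoxy)-4-(2-methylbut-3-yn-2-yloxy)phenyl]ethanone
Conditions: NaH (1.1 equiv), THF–DMF, 0 °C; MOMCl, 0 °C → rt
Reagents that add atoms: chloromethyl methyl ether (MOMCl), COCCl
Why: Williamson-type O-alkylation (MOM acetal formation) of the fully deprotonated, no longer chelated 2-phenoxide is routine for ortho-hydroxyacetophenones, and one equivalent of base leaves the far less acidic alkyne C–H and acetyl CH3 untouched.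

Step 3
Reactants: 4 1-[2-(methoxymethoxy)-4-(2-methylbut-3-yn-2-yloxy)phenyl]ethanone
Product: 5 1-[2-(methoxymethoxy)-4-(2-methylbut-3-en-2-yloxy)phenyl]ethanone
Conditions: H2 (1 atm, one equivalent taken up), Pd/CaCO3–Pb(OAc)2 (Lindlar catalyst), quinoline, EtOAc, rt
Reagents that add atoms: none
Why: Lindlar semi-hydrogenation of a terminal alkyne stops at the vinyl group on the lead- and quinoline-poisoned palladium surface, and the aryl ketone, the acetal and the tertiary C–O bond are inert at room temperature.

Step 4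
Reactants: 6 methyl 4-hydroxybenzoate; 2 3-chloro-3-methylbut-1-yne
Product: 7 methyl 4-(2-methylbut-3-yn-2-yloxy)benzoate
Conditions: K2CO3, KI (cat.), CuI (cat.), DMF, 60 °C, Ar
Reagents that add atoms: none
Why: The same copper-assisted Williamson-type propargylation applies, since the acidic para-acylphenol is a good partner and offers the only nucleophilic site.

Step 5
Reactants: 7 methyl 4-(2-methylbut-3-yn-2-yloxy)benzoate
Product: 8 methyl 4-(2-methylbut-3-en-2-yloxy)benzoate
Conditions: H2 (1 atm, one equivalent taken up), Pd/CaCO3–Pb(OAc)2 (Lindlar catalyst), quinoline, EtOAc, rt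
Reagents that add atoms: none
Why: Lindlar semi-hydrogenation, as in step 3, should convert the ethynyl group into the vinyl group without touching the ester or the aryl ether.

Step 6
Reactants: 5 1-[2-(methoxymethoxy)-4-(2-methylbut-3-en-2-yloxy)phenyl]ethanone; 8 methyl 4-(2-methylbut-3-en-2-yloxy)benzoate
Product: 9 1-[2-(methoxymethoxy)-4-(2-methylbut-3-en-2-yloxy)phenyl]-3-[4-(2-methylbut-3-en-2-yloxy)phenyl]propane-1,3-dione
Conditions: NaH (2.5 equiv), 8 (1.2 equiv), THF, slow addition of 5, 0 → 55 °C; then AcOH, 0 °C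
Reagents that add atoms: none
Why: In this crossed Claisen condensation the sodium enolate of 5 is acylated by the non-enolisable ester 8 and irreversible deprotonation of the β-diketone pulls the equilibrium over, while slow addition of 5 limits self-aldol reaction and 55 °C stays well below the onset of the [3,3] shift.

Step 7
Reactants: 9 1-[2-(methoxymethoxy)-4-(2-methylbut-3-en-2-yloxy)phenyl]-3-[4-(2-methylbut-3-en-2-yloxy)phenyl]propane-1,3-dione
Product: 13 1-[4-hydroxy-2-(methoxymethoxy)-5-(3-methylbut-2-enyl)phenyl]-3-[4-hydroxy-3-(3-methylbut-2-enyl)phenyl]propane-1,3-dione, via ring A ortho-dienone 10 (not isolated), via half-rearranged monoether 11 (not isolated), via ring B ortho-dienone 12 (not isolated)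
Conditions: N,N-diethylaniline (degassed), 140 °C, Ar
Reagents that add atoms: none
Why: Each aryl 1,1-dimethylallyl ether undergoes a concerted suprafacial [3,3]-sigmatropic shift through a chair-like six-membered transition state in which the O–CMe2 bond breaks as the vinyl CH2 bonds to the ortho carbon, giving the dienones 10 and 12, which enolise to the phenols 11 and 13. The closest known reaction type is the aromatic Claisen rearrangement of aryl tert-prenyl ethers to ortho-prenylphenols, which runs well below the temperature needed by simple allyl ethers because strain at the quaternary C–O bond is released and a trisubstituted alkene is gained. No ring is closed and no lasting stereocentre is made, since the sp3 carbons of 10 and 12 are erased on enolisation and the new alkenes carry two identical methyl groups. The selectivity needed is ring A C5 over C3, and the MOM cap should secure it: it removes the O2–H···O=C chelate that would localise double-bond character in C3–C4, its CH2OMe arm turns away from the carbonyl and covers C3 so that the bulky ether group sits on the C5 side, and C5 is para to the O2 donor. On ring B the two ortho carbons are equivalent, so no choice arises there. The basic solvent buffers the phenols and the enol as they form, which should suppress ionisation of the remaining ether and closure of prenylphenols to chromans, while the β-diketone and the acetal are thermally inert.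

Step 8
Reactants: 13 1-[4-hydroxy-2-(methoxymethoxy)-5-(3-methylbut-2-enyl)phenyl]-3-[4-hydroxy-3-(3-methylbut-2-enyl)phenyl]propane-1,3-dione
Product: 14 glycyrdione A, 1-[2,4-dihydroxy-5-(3-methylbut-2-enyl)phenyl]-3-[4-hydroxy-3-(3-methylbut-2-enyl)phenyl]propane-1,3-dione
Conditions: HCl (cat., ca. 0.2 M in MeOH), 0 °C → rt
Reagents that add atoms: none
Why: Acid-catalysed transacetalisation (MOM cleavage) is fastest for an acetal oxygen ortho to a carbonyl group, so dilute methanolic HCl at or below room temperature should release the chelated 2-hydroxyl before the prenylphenols or the diketone respond to the acid.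

Compound list
1 | 2,4-dihydroxyacetophenone | CC(=O)c1ccc(O)cc1O | starting material
2 | 3-chloro-3-methylbut-1-yne | C#CC(C)(C)Cl | starting material
3 | 1-[2-hydroxy-4-(2-methylbut-3-yn-2-yloxy)phenyl]ethanone | CC(=O)c1ccc(OC(C)(C)C#C)cc1O | intermediate
4 | 1-[2-(methoxymethoxy)-4-(2-methylbut-3-yn-2-yloxy)phenyl]ethanone | CC(=O)c1ccc(OC(C)(C)C#C)cc1OCOC | intermediate
5 | 1-[2-(methoxymethoxy)-4-(2-methylbut-3-en-2-yloxy)phenyl]ethanone | CC(=O)c1ccc(OC(C)(C)C=C)cc1OCOC | intermediate
6 | methyl 4-hydroxybenzoate | COC(=O)c1ccc(O)cc1 | starting material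
7 | methyl 4-(2-methylbut-3-yn-2-yloxy)benzoate | COC(=O)c1ccc(OC(C)(C)C#C)cc1 | intermediate
8 | methyl 4-(2-methylbut-3-en-2-yloxy)benzoate | COC(=O)c1ccc(OC(C)(C)C=C)cc1 | intermediate
9 | 1-[2-(methoxymethoxy)-4-(2-methylbut-3-en-2-yloxy)phenyl]-3-[4-(2-methylbut-3-en-2-yloxy)phenyl]propane-1,3-dione | C=CC(C)(C)Oc1ccc(C(=O)CC(=O)c2ccc(OC(C)(C)C=C)cc2OCOC)cc1 | intermediate
10 | 1-[6-(methoxymethoxy)-3-(3-methylbut-2-enyl)-4-oxocyclohexa-1,5-dien-1-yl]-3-[4-(2-methylbut-3-en-2-yloxy)phenyl]propane-1,3-dione (ring A ortho-dienone, racemic, transient) | C=CC(C)(C)Oc1ccc(C(=O)CC(=O)C2=CC(CC=C(C)C)C(=O)C=C2OCOC)cc1 | intermediate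
11 | 1-[4-hydroxy-2-(methoxymethoxy)-5-(3-methylbut-2-enyl)phenyl]-3-[4-(2-methylbut-3-en-2-yloxy)phenyl]propane-1,3-dione | C=CC(C)(C)Oc1ccc(C(=O)CC(=O)c2cc(CC=C(C)C)c(O)cc2OCOC)cc1 | intermediate
12 | 1-[4-hydroxy-2-(methoxymethoxy)-5-(3-methylbut-2-enyl)phenyl]-3-[3-(3-methylbut-2-enyl)-4-oxocyclohexa-1,5-dien-1-yl]propane-1,3-dione (ring B ortho-dienone, racemic, transient) | CC(C)=CCC1C=C(C(=O)CC(=O)c2cc(CC=C(C)C)c(O)cc2OCOC)C=CC1=O | intermediate
13 | 1-[4-hydroxy-2-(methoxymethoxy)-5-(3-methylbut-2-enyl)phenyl]-3-[4-hydroxy-3-(3-methylbut-2-enyl)phenyl]propane-1,3-dione | CC(C)=CCc1cc(C(=O)CC(=O)c2cc(CC=C(C)C)c(O)cc2OCOC)ccc1O | intermediate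
14 | glycyrdione A | CC(C)=CCc1cc(C(=O)CC(=O)c2cc(CC=C(C)C)c(O)cc2O)ccc1O | target

Total step count: 8. Longest linear sequence: 6 (steps 1, 2, 3, 6, 7, 8).

Steps most likely to fail

1. Step 7.
- Risk: the ring A migration may divide between C5 and C3, and the tertiary ethers may ionise and shed their allyl group before they rearrange.
- Fallback (from 1, using 8, back at 14): the ring A relay is moved from O4 to O2. C5 then becomes the para terminus of a Claisen–Cope cascade, and no regiochemical choice is left.
- MOMCl and K2CO3 in acetone at rt cap the unchelated 4-hydroxyl of 1 to give 1-[2-hydroxy-4-(methoxymethoxy)phenyl]ethanone F1.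
- Prenyl bromide and K2CO3 in DMF at 60 °C give 1-[4-(methoxymethoxy)-2-(3-methylbut-2-enyloxy)phenyl]ethanone F2.
- Heating in N,N-diethylaniline at about 190 °C moves the prenyl group by a [3,3] shift to C3, the only open ortho carbon, and on by a Cope shift to C5. This gives 1-[2-hydroxy-4-(methoxymethoxy)-5-(3-methylbut-2-enyl)phenyl]ethanone F3.
- Condensation with 8 as in step 6, with one more equivalent of NaH for the free phenol, gives 1-[2-hydroxy-4-(methoxymethoxy)-5-(3-methylbut-2-enyl)phenyl]-3-[4-(2-methylbut-3-en-2-yloxy)phenyl]propane-1,3-dione F4.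
- The one remaining ether, on the symmetric ring B, is rearranged as in step 7 to 1-[2-hydroxy-4-(methoxymethoxy)-5-(3-methylbut-2-enyl)phenyl]-3-[4-hydroxy-3-(3-methylbut-2-enyl)phenyl]propane-1,3-dione F5.
- Methanolic HCl as in step 8 then gives 14.

2. Step 8.
- Risk: the acid may close the freed 2-hydroxyl onto the enolised diketone with loss of water, or add a phenol across its neighbouring prenyl double bond.
- Fallback (from 3, using 8, back at 14): the acetal cap is replaced by a benzyl ether, which is removed by chelation-directed Lewis-acid dealkylation with no protic acid present.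
- BnBr and K2CO3 in DMF give 1-[2-(benzyloxy)-4-(2-methylbut-3-yn-2-yloxy)phenyl]ethanone F6.
- Semi-hydrogenation as in step 3, which leaves benzyl ethers intact, gives 1-[2-(benzyloxy)-4-(2-methylbut-3-en-2-yloxy)phenyl]ethanone F7.
- Condensation with 8 as in step 6 gives 1-[2-(benzyloxy)-4-(2-methylbut-3-en-2-yloxy)phenyl]-3-[4-(2-methylbut-3-en-2-yloxy)phenyl]propane-1,3-dione F8.
- Heating as in step 7 gives 1-[2-(benzyloxy)-4-hydroxy-5-(3-methylbut-2-enyl)phenyl]-3-[4-hydroxy-3-(3-methylbut-2-enyl)phenyl]propane-1,3-dione F9.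
- Excess MgBr2·OEt2 in toluene–Et2O at 60–70 °C then cleaves the cap. Magnesium held between the ring A carbonyl oxygen and O2 opens only this benzyl C–O bond to bromide, and mild aqueous work-up gives 14.

3. Step 6.
- Risk: acylation by the electron-rich ester may be too slow within the temperature ceiling set by the heat-sensitive ethers, so that self-aldol condensation of the ketone takes over.
- Fallback (from 8, using 5, back at 9): the C–C bond is made by an aldol addition at low temperature and the oxidation level is adjusted afterwards.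
- i-Bu2AlH (2.2 equiv) in CH2Cl2 at −78 → 0 °C reduces 8 to [4-(2-methylbut-3-en-2-yloxy)phenyl]methanol F10.
- MnO2 in CH2Cl2 at rt gives 4-(2-methylbut-3-en-2-yloxy)benzaldehyde F11.
- The lithium enolate of 5 (LiN(i-Pr)2, THF, −78 °C) adds to F11 to give racemic 3-hydroxy-1-[2-(methoxymethoxy)-4-(2-methylbut-3-en-2-yloxy)phenyl]-3-[4-(2-methylbut-3-en-2-yloxy)phenyl]propan-1-one F12.
- Dess–Martin periodinane with NaHCO3 in CH2Cl2 at 0 °C → rt oxidises the carbinol to the β-diketone 9.

Further compounds
F1 | step 7 | 1-[2-hydroxy-4-(methoxymethoxy)phenyl]ethanone | CC(=O)c1ccc(OCOC)cc1O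
F2 | step 7 | 1-[4-(methoxymethoxy)-2-(3-methylbut-2-enyloxy)phenyl]ethanone | CC(=O)c1ccc(OCOC)cc1OCC=C(C)C
F3 | step 7 | 1-[2-hydroxy-4-(methoxymethoxy)-5-(3-methylbut-2-enyl)phenyl]ethanone | CC(=O)c1cc(CC=C(C)C)c(OCOC)cc1O
F4 | step 7 | 1-[2-hydroxy-4-(methoxymethoxy)-5-(3-methylbut-2-enyl)phenyl]-3-[4-(2-methylbut-3-en-2-yloxy)phenyl]propane-1,3-dione | C=CC(C)(C)Oc1ccc(C(=O)CC(=O)c2cc(CC=C(C)C)c(OCOC)cc2O)cc1
F5 | step 7 | 1-[2-hydroxy-4-(methoxymethoxy)-5-(3-methylbut-2-enyl)phenyl]-3-[4-hydroxy-3-(3-methylbut-2-enyl)phenyl]propane-1,3-dione | CC(C)=CCc1cc(C(=O)CC(=O)c2cc(CC=C(C)C)c(OCOC)cc2O)ccc1O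
F6 | step 8 | 1-[2-(benzyloxy)-4-(2-methylbut-3-yn-2-yloxy)phenyl]ethanone | CC(=O)c1ccc(OC(C)(C)C#C)cc1OCc2ccccc2
F7 | step 8 | 1-[2-(benzyloxy)-4-(2-methylbut-3-en-2-yloxy)phenyl]ethanone | CC(=O)c1ccc(OC(C)(C)C=C)cc1OCc2ccccc2
F8 | step 8 | 1-[2-(benzyloxy)-4-(2-methylbut-3-en-2-yloxy)phenyl]-3-[4-(2-methylbut-3-en-2-yloxy)phenyl]propane-1,3-dione | C=CC(C)(C)Oc1ccc(C(=O)CC(=O)c2ccc(OC(C)(C)C=C)cc2OCc3ccccc3)cc1
F9 | step 8 | 1-[2-(benzyloxy)-4-hydroxy-5-(3-methylbut-2-enyl)phenyl]-3-[4-hydroxy-3-(3-methylbut-2-enyl)phenyl]propane-1,3-dione | CC(C)=CCc1cc(C(=O)CC(=O)c2cc(CC=C(C)C)c(O)cc2OCc3ccccc3)ccc1O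
F10 | step 6 | [4-(2-methylbut-3-en-2-yloxy)phenyl]methanol | C=CC(C)(C)Oc1ccc(CO)cc1
F11 | step 6 | 4-(2-methylbut-3-en-2-yloxy)benzaldehyde | C=CC(C)(C)Oc1ccc(C=O)cc1
F12 | step 6 | 3-hydroxy-1-[2-(methoxymethoxy)-4-(2-methylbut-3-en-2-yloxy)phenyl]-3-[4-(2-methylbut-3-en-2-yloxy)phenyl]propan-1-one (racemic) | C=CC(C)(C)Oc1ccc(C(O)CC(=O)c2ccc(OC(C)(C)C=C)cc2OCOC)cc1
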